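**Remark on the chemistry (assumption):** the diaryl ether axis is taken as freely rotating, so the target has no stereogenic element. Ring A is numbered C1 (OH), C2 (Br), C4 (Br), C6 (ether O); ring B is numbered C1′ (ether O), C2′ (Br), C5′ (Br), C6′ (OH).

## Analysis of the target

The target 18 is a diphenyl ether of formula C12H6Br4O3, two benzene rings joined through one oxygen, with no further ring and no stereocentre. Ring A carries OH at C1, Br at C2 and C4 and the ether oxygen at C6, while ring B carries the ether oxygen at C1′, Br at C2′ and C5′ and OH at C6′, so each ring is a brominated catechol unit and the two rings are not related by symmetry. The sensitive groups are four aryl C–Br bonds, which are open to metal insertion, halogen–metal exchange and reduction, and two electron-rich phenols that oxidise easily once free. The synthesis is hard because the ether bond joins two crowded carbons (C6 beside C1–OH, C1′ between C2′–Br and C6′–OH), neither ring has an activating group for SNAr, and a metal-catalysed etherification would have to pick one carbon–halogen bond out of five. The bromines of ring B lie ortho to the oxygens, a pattern that electrophilic bromination of a catechol ether (para attack) cannot give, so they cannot be added late. The strategy rests on ring A, whose two oxygens sit on the adjacent carbons C1 and C6 with Br on C2 beside C1, which is the pattern left when a nucleophile and an electrophile add across the C1–C6 triple bond of 3,5-dibromobenzyne, the nucleophile at C6 away from the bromine and the electrophile at C1. Ring B in turn has the 3,6-disubstitution pattern that twofold ortho-lithiation of a catechol dimethyl ether delivers.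

## Retrosynthetic reasoning

**18 ⇒ 17.** The last operation is removal of the methyl group from the oxygen on C6′. A methyl ether is chosen because it survives organolithium and organomagnesium reagents and the fluoride source of the coupling. It also leaves the ring B nucleophile with a single O–H, so no acidic proton is present when the rings are joined. The forward step has to cleave one O–CH3 bond without touching the diaryl ether or the C–Br bonds.

**17 ⇒ 14.** The C1–O bond of the ring A hydroxyl is traced back to a C1–I bond. Iodine is the halogen an aryl anion takes up fastest, and it is the one halogen that can be told apart from four bromines in a halogen–magnesium exchange. The forward sequence must exchange only iodine, attach boron at C1 and oxidise the C–B bond to C–O.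

**14 ⇒ 5 + 9 + 10.** The O–C6 bond and the C1–I bond are cut together. This reveals 3,5-dibromobenzyne 12, released from silyl triflate 5, the phenoxide 11 of phenol 9, and perfluorohexyl iodide 10 as iodine donor. The cut is made on the ring A side because only there does the vicinal O,O pattern with a flanking bromine map onto an aryne. On the ring B side the oxygen-bearing carbon lies between a bromine and the second oxygen and offers no such handle. The gain is convergence: both rings carry all their bromines before they are joined, and the hindered phenol is arylated without a transition metal. The forward reaction must direct the phenoxide to C6, and must iodinate the aryl anion 13 at C1 before it is protonated or loses the neighbouring bromide.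

**5 ⇒ 2 ⇒ 1.** The C6–Si and O–S bonds of 5 are cut. 2,4,6-Tribromophenol 1 already has bromine at C2 and C4 and a third bromine where silicon is needed. After O-silylation to 2, exchange of one of the two equivalent ortho bromines gives aryllithium 3, whose silyl group migrates from oxygen to carbon to give phenoxide 4; sulfonylation of 4 gives 5. The forward sequence must exchange an ortho and not the para bromine.

**9 ⇒ 8 ⇒ 6.** Phenol 9 comes from the symmetric dimethyl ether 8 by loss of one of two equivalent methyl groups. Both C–Br bonds of 8 are then cut back to veratrole 6 through the dilithio compound 7, because the two methoxy groups direct metalation to exactly C3 and C6. The forward steps must lithiate twice and then stop the demethylation after one methyl.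

## Alternatives that were turned down

Alternative 1: Ring B would be built instead of bought. It is cut at C1′–C2′ and C5′–C6′ into a four-carbon diene that carries both bromines, 2,5-dibromothiophene 1,1-dioxide A2, and a two-carbon alkyne that carries the aryloxy group and a boron placeholder for the C6′ hydroxyl, 2-{[2-(benzyloxy)phenoxy]ethynyl}-4,4,5,5-tetramethyl-1,3,2-dioxaborolane A3.

The key step in the forward direction would be an inverse-demand (4+2) cycloaddition of the electron-poor sulfone diene A2 with the ynol ether A3. Cheletropic extrusion of the sulfonyl bridge would then aromatise the adduct to the aryl boronate 2-{2-[2-(benzyloxy)phenoxy]-3,6-dibromophenyl}-4,4,5,5-tetramethyl-1,3,2-dioxaborolane A1.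

In its favour, A2 is symmetric, so there is no regiochemical question and both ring B bromines of A1 arrive at C2′ and C5′ with certainty. On this point the cycloaddition is stronger than an aryne addition, which relies on a directing effect.

Against it, A2 dimerises readily, and the cycloaddition would have to outrun that at an alkyne that is crowded and made less nucleophilic by boron, while creating four contiguous substituents. A3 is itself a sensitive compound several steps from commercial material. Ring A of A1 still has no bromine, so three operations follow A1: a debenzylation that avoids hydrogenolysis, a dibromination that must touch ring A only, and oxidation of the boronate.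

In comparison, the union that gives A1 is no better precedented than the aryne coupling and leaves more work after it. The chosen strategy joins two fully brominated rings and needs two routine steps afterwards.

Alternative 2: Ring A would be built by a (3+3) condensation. It is cut at C2–C3 and C5–C6 into a ketone piece C2–C1–C6, 1-(3,6-dibromo-2-methoxyphenoxy)propan-2-one A5, made from phenol 9 by O-alkylation with a haloacetone, and bromomalonaldehyde A6, which supplies C3, C4 with its bromine, and C5.

The key step in the forward direction would have both α-carbons of A5 condense under base with the two aldehyde groups of A6. Dehydration and tautomerisation would then give the phenol 4-bromo-2-(3,6-dibromo-2-methoxyphenoxy)phenol A4. Bromination of A4 at C2, the only open position ortho or para to its hydroxyl, would lead on to 17.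

In its favour, the bond from the hindered ring B oxygen is made by a simple SN2 alkylation on the way to A5, which is easier than any arylation, the aryne included. No halogen has to be distinguished by a metal. The step count (six, all in one line) is no worse than the chosen route (seven in total, five in the longest line).

Against it, this kind of phenol synthesis works with ketones activated on both α-carbons, whereas A5 has one weakly activated CH2 and a plain methyl group. Under base A6 is a stabilised enolate and a poor electrophile, and as an α-bromo carbonyl compound it invites displacement of bromide by the ketone enolate. Self-condensation of A5 competes as well, so the formation of A4 is doubtful.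

In comparison, the ring construction that gives A4 is the weak point and the sequence is fully linear. The chosen strategy keeps both rings intact from commercial arenes, is convergent, and puts its risk in a step whose two elementary events, phenoxide addition to an aryne and iodination of an aryl anion, are each fast.

Alternative 3: The ring B bromines would come from carboxyl groups. The C2′–Br and C5′–Br bonds are traced back to two carboxyl groups, that is to 2-(3,5-dibromo-2-methoxyphenoxy)-3-methoxyterephthalic acid A8.

The key step in the forward direction would excite the carboxylates of divalent copper formed from A8 at 365 nm. They would decarboxylate to aryl radicals, and each radical would take a bromine atom from an N-bromo hydantoin donor to give the tetrabromide 1,5-dibromo-3-(3,6-dibromo-2-methoxyphenoxy)-2-methoxybenzene A7. Twofold demethylation of A7 would give 18.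

In its favour, decarboxylative halogenation of aryl carboxylic acids is an established reaction type, so on precedent this step is stronger than the aryne coupling. The carboxyl groups of A8, as esters, would also help an SNAr ether formation at C1′.

Against it, two radical brominations must both succeed in one molecule, and every aryl radical that abstracts hydrogen gives an under-brominated ether that is hard to separate from A7. Only the C2′ carboxyl is ortho to C1′, so the SNAr activation is modest. A8 needs a long synthesis, and its substitution pattern comes from the same dilithiation of veratrole that gives the bromines of 8 directly when quenched with a bromine donor.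

In comparison, the carboxyl detour through A8 adds steps to reach a pattern available in one. The chosen route sets every bromine on monocyclic material by ionic chemistry and is shorter, at the price of an untested union.

Key step: step 5

## Route

Step 1
Reactants: 1 2,4,6-tribromophenol
Product: 2 (2,4,6-tribromophenoxy)trimethylsilane
Conditions: HMDS (0.7 equiv), THF, reflux; evaporate, use crude
Reagents that add atoms: hexamethyldisilazane, C[Si](C)(C)N[Si](C)(C)C
Why: O-silylation of an acidic phenol by a silazane; ammonia is the only by-product and leaves on evaporation, so the moisture-sensitive aryl silyl ether needs no aqueous work-up.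

Step 2
Reactants: 2 (2,4,6-tribromophenoxy)trimethylsilane
Product: 5 2,4-dibromo-6-(trimethylsilyl)phenyl trifluoromethanesulfonate, via ortho-lithiated silyl ether 3 (not isolated), via lithium silylphenoxide 4 (not isolated)
Conditions: n-BuLi (1.05 equiv), THF, −100 → −80 °C; then Tf2O (1.2 equiv), −100 → −78 °C; cold aq. NaHCO3
Reagents that add atoms: trifluoromethanesulfonic anhydride, O=S(=O)(OS(=O)(=O)C(F)(F)F)C(F)(F)F
Why: Bromine–lithium exchange is expected at one of the two equivalent bromines ortho to the silyloxy group (favoured over para by the inductive effect and lithium coordination of oxygen), a retro-Brook 1,3 O→C silyl shift then gives the phenoxide, and O-triflation completes the standard sequence from ortho-bromophenols to ortho-silylaryl triflates; the lithiated carbon of 3 has no halogen beside it, so no aryne can form at this stage.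

Step 3
Reactants: 6 veratrole (1,2-dimethoxybenzene)
Product: 8 1,4-dibromo-2,3-dimethoxybenzene, via 3,6-dilithioveratrole 7 (not isolated)
Conditions: n-BuLi (3 equiv), TMEDA (3 equiv), Et2O/hexane, 0 °C → rt → reflux; then cannulate into BrCCl2CCl2Br (3 equiv), THF, −78 °C → rt
Reagents that add atoms: 1,2-dibromo-1,1,2,2-tetrachloroethane, BrC(Cl)(Cl)C(Cl)(Cl)Br
Why: Twofold directed ortho-metalation, each methoxy group guiding lithium to its free ortho position, followed by halogen-philic bromination with a positive-bromine donor that collapses to tetrachloroethene and LiBr; inverse addition keeps the aryl bromide away from unreacted aryllithium and so limits bromine–lithium scrambling.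

Step 4
Reactants: 8 1,4-dibromo-2,3-dimethoxybenzene
Product: 9 3,6-dibromo-2-methoxyphenol
Conditions: NaSEt (1.5 equiv), DMF, 90–100 °C; aq. HCl; acid–base extraction
Reagents that add atoms: none
Why: SN2 demethylation by thiolate at one of two equivalent methyl groups; the phenoxide formed shuts down loss of the second methyl because the leaving group would be a dianion, and the ortho bromine makes the first aryloxide a good enough leaving group that a moderate temperature should suffice, below what thiolate attack on an unactivated C–Br bond needs.

Step 5
Reactants: 5 2,4-dibromo-6-(trimethylsilyl)phenyl trifluoromethanesulfonate; 9 3,6-dibromo-2-methoxyphenol; 10 perfluorohexyl iodide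
Product: 14 1,4-dibromo-2-(3,5-dibromo-2-iodophenoxy)-3-methoxybenzene, via potassium phenoxide 11 (not isolated), via 3,5-dibromobenzyne 12 (not isolated), via arylpotassium adduct 13 (not isolated)
Conditions: 9 (1.5 equiv), KH (1.5 equiv), THF, 0 °C → rt; then 18-crown-6 (3 equiv), C6F13I (5 equiv), KF (3 equiv), 0 °C, dark; 5 (1.0 equiv) in THF added over 4 h, 0 °C → rt
Reagents that add atoms: perfluorohexyl iodide (compound 10), FC(F)(F)C(F)(F)C(F)(F)C(F)(F)C(F)(F)C(F)(F)I
Why: Proposed new method: fluoride attacks the silicon of 5 and triflate leaves to give 3,5-dibromobenzyne 12; the closest known reaction type is the three-component aryne coupling in which a nitrogen or sulfur nucleophile adds and the aryl anion is halogenated by a polyhaloalkane, and the plain two-component O-arylation of phenols by silylaryl triflates is routine. The C2 bromine withdraws electron density and distorts the triple bond so that C6 is the more linear, more electrophilic carbon, so phenoxide 11 should add at C6 (O–C6 bond) and the charge develops at C1, where the adjacent C–Br bond stabilises it. The C4 bromine pulls weakly the other way but is overridden, and attack at C1 would also force the doubly ortho-substituted phenoxide against the C2 bromine. The aryl anion 13 is then iodinated at C1 by halogen-philic attack on the iodine of 10 (C1–I bond), a transfer expected to be close to diffusion-controlled, and the perfluorohexyl anion released collapses to perfluorohex-1-ene and KF; no ring is closed and no stereocentre is formed. The step needs regioselective addition, secured by the C2 bromine, and iodination that outruns both protonation and loss of bromide from the ortho-bromoaryl anion. The second is secured by a phenoxide fully pre-formed with KH so that no O–H remains, an ether solvent without acidic C–H bonds, a potassium/crown cation in place of an ammonium ion, low temperature, slow addition of 5 and a five-fold excess of 10. The phenoxide, flanked by Br and OMe, is a poor partner for copper coupling but should add readily to an aryne, and the dark suppresses electron transfer from the phenoxide to 10.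

Step 6
Reactants: 14 1,4-dibromo-2-(3,5-dibromo-2-iodophenoxy)-3-methoxybenzene
Product: 17 2,4-dibromo-6-(3,6-dibromo-2-methoxyphenoxy)phenol, via arylmagnesium chloride 15 (not isolated), via dimethyl arylboronate 16 (not isolated)
Conditions: iPrMgCl·LiCl (1.05 equiv), THF, −78 °C, 20 min; B(OMe)3 (2 equiv), −78 → −20 °C; AcOH, 30% aq. H2O2, 0 °C → rt; aq. Na2S2O3
Reagents that add atoms: hydrogen peroxide, OO
Why: Iodine–magnesium exchange is far faster than bromine–magnesium exchange and this iodine is further activated by the ortho bromine and ortho aryloxy group, so one equivalent at −78 °C should touch only C1; ortho-bromoarylmagnesium species keep their bromide below about −20 °C, and borate formation followed by peroxide oxidation (1,2-aryl shift from boron to oxygen) under weakly acidic conditions should give the phenol while limiting base-promoted protodeboronation.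

Step 7
Reactants: 17 2,4-dibromo-6-(3,6-dibromo-2-methoxyphenoxy)phenol
Product: 18 2,4-dibromo-6-(3,6-dibromo-2-hydroxyphenoxy)phenol
Conditions: BBr3 (3 equiv), CH2Cl2, −78 °C → rt; H2O
Reagents that add atoms: none
Why: Lewis-acid cleavage of an aryl methyl ether, bromide attacking the methyl group of the O–B adduct; the diaryl ether and the aryl C–Br bonds are inert to BBr3, which makes this the usual closing step for hydroxylated polybrominated diphenyl ethers.

## Compound list

1 | 2,4,6-tribromophenol | Oc1c(Br)cc(Br)cc1Br | starting material
2 | (2,4,6-tribromophenoxy)trimethylsilane | C[Si](C)(C)Oc1c(Br)cc(Br)cc1Br | intermediate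
3 | [3,5-dibromo-2-(trimethylsilyloxy)phenyl]lithium | [Li]c1cc(Br)cc(Br)c1O[Si](C)(C)C | intermediate
4 | lithium 2,4-dibromo-6-(trimethylsilyl)phenoxide | [Li+].[O-]c1c(Br)cc(Br)cc1[Si](C)(C)C | intermediate
5 | 2,4-dibromo-6-(trimethylsilyl)phenyl trifluoromethanesulfonate | C[Si](C)(C)c1cc(Br)cc(Br)c1OS(=O)(=O)C(F)(F)F | intermediate
6 | veratrole (1,2-dimethoxybenzene) | COc1ccccc1OC | starting material
7 | 3,6-dilithioveratrole, (2,3-dimethoxy-1,4-phenylene)dilithium | [Li]c1ccc([Li])c(OC)c1OC | intermediate
8 | 1,4-dibromo-2,3-dimethoxybenzene | COc1c(Br)ccc(Br)c1OC | intermediate
9 | 3,6-dibromo-2-methoxyphenol | COc1c(Br)ccc(Br)c1O | intermediate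
10 | perfluorohexyl iodide (1,1,1,2,2,3,3,4,4,5,5,6,6-tridecafluoro-6-iodohexane) | FC(F)(F)C(F)(F)C(F)(F)C(F)(F)C(F)(F)C(F)(F)I | starting material
11 | potassium 3,6-dibromo-2-methoxyphenoxide | [K+].[O-]c1c(Br)ccc(Br)c1OC | intermediate
12 | 3,5-dibromobenzyne (3,5-dibromo-1,2-didehydrobenzene) | C1#CC(Br)=CC(Br)=C1 | intermediate
13 | [2,4-dibromo-6-(3,6-dibromo-2-methoxyphenoxy)phenyl]potassium | [K]c1c(Br)cc(Br)cc1Oc1c(Br)ccc(Br)c1OC | intermediate
14 | 1,4-dibromo-2-(3,5-dibromo-2-iodophenoxy)-3-methoxybenzene | COc1c(Br)ccc(Br)c1Oc1cc(Br)cc(Br)c1I | intermediate
15 | [2,4-dibromo-6-(3,6-dibromo-2-methoxyphenoxy)phenyl]magnesium chloride | COc1c(Br)ccc(Br)c1Oc1cc(Br)cc(Br)c1[Mg]Cl | intermediate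
16 | dimethyl [2,4-dibromo-6-(3,6-dibromo-2-methoxyphenoxy)phenyl]boronate | COB(OC)c1c(Br)cc(Br)cc1Oc1c(Br)ccc(Br)c1OC | intermediate
17 | 2,4-dibromo-6-(3,6-dibromo-2-methoxyphenoxy)phenol | COc1c(Br)ccc(Br)c1Oc1cc(Br)cc(Br)c1O | intermediate
18 | 2,4-dibromo-6-(3,6-dibromo-2-hydroxyphenoxy)phenol | Oc1c(Br)cc(Br)cc1Oc1c(Br)ccc(Br)c1O | target

## Step count and risk

Total: 7 steps. Longest linear sequence: 5 steps (6 → 8 → 9 → 14 → 17 → 18, or equally 1 → 2 → 5 → 14 → 17 → 18).

**Step 5 (key step, proposed new method).**
- What may go wrong: the aryl anion 13 is protonated before it meets 10, which gives the ether without iodine. It may also lose the neighbouring bromide to form a second aryne that oligomerises. Phenoxide 11 may be drained by addition to the perfluorohex-1-ene formed from 10, or by electron transfer to 10. All of these follow from the high basicity and short lifetime of an ortho-bromoaryl anion and from the electrophilic by-product of the iodine donor.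
- Fallback (known chemistry), from 9 back to 14: 2,4-dibromo-6-fluoroaniline F1 (taken as commercial) is oxidised with NaBO3·4H2O in AcOH at 55 °C to 1,5-dibromo-3-fluoro-2-nitrobenzene F2. Phenol 9 displaces the fluoride of F2 (K2CO3, DMF, 60–80 °C; SNAr ortho to the nitro group, fluoride leaving far faster than bromide) to give 1,4-dibromo-2-(3,5-dibromo-2-nitrophenoxy)-3-methoxybenzene F3. Reduction with Fe/NH4Cl in EtOH/H2O, which spares C–Br bonds, gives 2,4-dibromo-6-(3,6-dibromo-2-methoxyphenoxy)aniline F4. Diazotisation with NaNO2 in H2SO4/AcOH at 0 °C gives 2,4-dibromo-6-(3,6-dibromo-2-methoxyphenoxy)benzenediazonium hydrogen sulfate F5, and KI converts it to 14 (Sandmeyer-type iodination), where the route resumes at step 6.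

**Step 6.**
- What may go wrong: exchange at a bromine beside the intended iodine, loss of bromide from 15 on warming before the borate has formed, or protodeboronation of the doubly ortho-substituted boronate 16 during oxidation. Each would give under-functionalised ether.
- Fallback, from 14 back to 17: 15 is formed as before at −78 °C and captured directly with tert-butyl peroxybenzoate (−78 → −20 °C), a classical electrophilic oxygenation of a Grignard reagent that needs no boron intermediate. This gives 1,4-dibromo-2-(3,5-dibromo-2-tert-butoxyphenoxy)-3-methoxybenzene F6. CF3CO2H in CH2Cl2 then removes the tert-butyl group as 2-methylpropene to give 17.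

**Step 4.**
- What may go wrong: thiolate attack at a C–Br bond (substitution or reductive loss of bromine) competing with demethylation, or stalling before full conversion.
- Fallback, from 8 back to 9: exhaustive demethylation with BBr3 in CH2Cl2 gives 3,6-dibromobenzene-1,2-diol F7. One O-methylation with MeI (1.0 equiv) and Li2CO3 in DMF at rt then gives 9. The monoanion of the diol forms much more readily than the dianion, the symmetry allows only one mono-ether, and unreacted F7 and recovered 8 are separated and recycled.

**Step 3.**
- What may go wrong: incomplete second lithiation, and bromine–lithium scrambling between remaining aryllithium sites and aryl bromide as it forms. Both would give mono- and mis-brominated material that is hard to separate from 8.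
- Fallback, from 6 back to 8: the dilithiation is quenched with Me3SiCl, which cannot scramble, to give 1,2-dimethoxy-3,6-bis(trimethylsilyl)benzene F8. F8 is purified by crystallisation and then converted by electrophilic ipso-bromodesilylation (Br2, CH2Cl2, 0 °C) into 8.

## Further compounds

F1 | step 5 | 2,4-dibromo-6-fluoroaniline | Nc1c(F)cc(Br)cc1Br
F2 | step 5 | 1,5-dibromo-3-fluoro-2-nitrobenzene | [O-][N+](=O)c1c(F)cc(Br)cc1Br
F3 | step 5 | 1,4-dibromo-2-(3,5-dibromo-2-nitrophenoxy)-3-methoxybenzene | COc1c(Br)ccc(Br)c1Oc1cc(Br)cc(Br)c1[N+](=O)[O-]
F4 | step 5 | 2,4-dibromo-6-(3,6-dibromo-2-methoxyphenoxy)aniline | COc1c(Br)ccc(Br)c1Oc1cc(Br)cc(Br)c1N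
F5 | step 5 | 2,4-dibromo-6-(3,6-dibromo-2-methoxyphenoxy)benzenediazonium hydrogen sulfate | COc1c(Br)ccc(Br)c1Oc1cc(Br)cc(Br)c1[N+]#N.OS(=O)(=O)[O-]
F6 | step 6 | 1,4-dibromo-2-(3,5-dibromo-2-tert-butoxyphenoxy)-3-methoxybenzene | COc1c(Br)ccc(Br)c1Oc1cc(Br)cc(Br)c1OC(C)(C)C
F7 | step 4 | 3,6-dibromobenzene-1,2-diol | Oc1c(Br)ccc(Br)c1O
F8 | step 3 | 1,2-dimethoxy-3,6-bis(trimethylsilyl)benzene | COc1c([Si](C)(C)C)ccc([Si](C)(C)C)c1OC
A1 | alternative 1 | 2-{2-[2-(benzyloxy)phenoxy]-3,6-dibromophenyl}-4,4,5,5-tetramethyl-1,3,2-dioxaborolane | CC1(C)OB(c2c(Br)ccc(Br)c2Oc2ccccc2OCc2ccccc2)OC1(C)C
A2 | alternative 1 | 2,5-dibromothiophene 1,1-dioxide | O=S1(=O)C(Br)=CC=C1Br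
A3 | alternative 1 | 2-{[2-(benzyloxy)phenoxy]ethynyl}-4,4,5,5-tetramethyl-1,3,2-dioxaborolane | CC1(C)OB(C#COc2ccccc2OCc2ccccc2)OC1(C)C
A4 | alternative 2 | 4-bromo-2-(3,6-dibromo-2-methoxyphenoxy)phenol | COc1c(Br)ccc(Br)c1Oc1cc(Br)ccc1O
A5 | alternative 2 | 1-(3,6-dibromo-2-methoxyphenoxy)propan-2-one | COc1c(Br)ccc(Br)c1OCC(C)=O
A6 | alternative 2 | bromomalonaldehyde (2-bromopropanedial) | O=CC(Br)C=O
A7 | alternative 3 | 1,5-dibromo-3-(3,6-dibromo-2-methoxyphenoxy)-2-methoxybenzene | COc1c(Br)cc(Br)cc1Oc1c(Br)ccc(Br)c1OC
A8 | alternative 3 | 2-(3,5-dibromo-2-methoxyphenoxy)-3-methoxyterephthalic acid | COc1c(Br)cc(Br)cc1Oc1c(C(=O)O)ccc(C(=O)O)c1OC
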